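Ring B of the isoflavone is cut at C1'–C2' and traced back to a four-membered ring. Heating a 4-alkenyl-4-methoxy-3-benzyloxycyclobutenone should open it to a dienylketene that closes to the hexasubstituted benzene in one operation. This places the free 2'-OH para to the 5'-OMe, the 4'-oxygen next to it, the hydrated prenyl chain at C6' and a two-carbon handle at C1'. This 1,2,4-trioxygenated pattern of ring B is the feature exploited. The precursor carries both side chains on a Z-trisubstituted alkene attached to the carbinol carbon of a benzyl semisquarate adduct. The handle later becomes C3/C4 of the chromone by a deoxybenzoin ring closure.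

Key step: step 10

Remark: the precursor is carried as a racemate and as the Z alkene that the dibromoalkene route delivers, because its stereocentre and its alkene geometry are both erased on aromatisation. Both silyl ethers are triethylsilyl, so that only the primary one is oxidised in step 12 and the tertiary one falls in the same mild acid step that frees ring A.

Step 1
Reactants: 1 squaric acid (3,4-dihydroxycyclobut-3-ene-1,2-dione); 2 benzyl alcohol
Product: 3 dibenzyl squarate (3,4-bis(benzyloxy)cyclobut-3-ene-1,2-dione)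
Conditions: BnOH (2.2 equiv), toluene, reflux, Dean–Stark
Reagents that add atoms: benzyl alcohol (second equivalent), OCc1ccccc1
Why: Squaric acid is a strong vinylogous acid whose two hydroxyls are each esterified by one molecule of benzyl alcohol once water is removed azeotropically (Fischer-type esterification), the standard way to dialkyl squarates.

Step 2
Reactants: 3 dibenzyl squarate
Product: 5 3-(benzyloxy)cyclobut-3-ene-1,2-dione, via 4-hydroxy-2,3-bis(benzyloxy)cyclobut-2-en-1-one 4 (not isolated)
Conditions: LiAlH(Ot-Bu)3, THF, −78 → −20 °C; then aq. HCl (cat.), CH2Cl2, 0 °C → rt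
Reagents that add atoms: water, O
Why: 1,2-Reduction of one carbonyl by the bulky hydride gives the hydroxycyclobutenone, which under acid should undergo the known allylic transposition–hydrolysis to the semisquarate, losing benzyl alcohol and taking its new carbonyl oxygen from water.

Step 3
Reactants: 6 propane-1,3-diol
Product: 7 3-(triethylsilyloxy)propan-1-ol
Conditions: NaH (1.0 equiv), THF, rt; then Et3SiCl (1.0 equiv), 0 °C → rt
Reagents that add atoms: chlorotriethylsilane, CC[Si](Cl)(CC)CC
Why: O-Silylation of the sparingly soluble monosodium alkoxide of a symmetrical diol should favour the mono-ether (monoprotection of a diol).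

Step 4
Reactants: 7 3-(triethylsilyloxy)propan-1-ol
Product: 8 3-(triethylsilyloxy)propanal
Conditions: Dess–Martin periodinane, pyridine, CH2Cl2, 0 °C → rt
Reagents that add atoms: none
Why: Dess–Martin oxidation under buffered conditions should convert the primary alcohol to the aldehyde without cleaving the silyl ether or causing β-elimination.

Step 5
Reactants: 8 3-(triethylsilyloxy)propanal
Product: 9 (4,4-dibromobut-3-enyloxy)triethylsilane
Conditions: CBr4, PPh3, Zn dust, CH2Cl2, rt; then 8, 0 °C → rt
Reagents that add atoms: carbon tetrabromide, BrC(Br)(Br)Br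
Why: Corey–Fuchs (Ramirez) dibromo-olefination; the zinc variant forms the dibromomethylene ylide without free Ph3PBr2, which spares the acid-labile silyl ether.

Step 6
Reactants: 10 3-methylbutane-1,3-diol
Product: 11 4-iodo-2-methylbutan-2-ol
Conditions: I2, PPh3, imidazole, CH2Cl2, 0 °C → rt
Reagents that add atoms: iodine, II
Why: Appel-type iodination should be selective for the primary hydroxyl, because the tertiary one is too hindered to be activated and displaced.

Step 7
Reactants: 11 4-iodo-2-methylbutan-2-ol
Product: 12 triethyl[(4-iodo-2-methylbutan-2-yl)oxy]silane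
Conditions: Et3SiOTf, 2,6-lutidine, CH2Cl2, −78 → 0 °C
Reagents that add atoms: triethylsilyl trifluoromethanesulfonate, CC[Si](CC)(CC)OS(=O)(=O)C(F)(F)F
Why: A silyl triflate with a hindered pyridine base is the standard O-silylation of tertiary alcohols and leaves a primary iodide untouched.

Step 8
Reactants: 12 triethyl[(4-iodo-2-methylbutan-2-yl)oxy]silane; 9 (4,4-dibromobut-3-enyloxy)triethylsilane
Product: 14 (Z)-4-bromo-7-methyl-1,7-bis(triethylsilyloxy)oct-3-ene (bromine cis to the CH2CH2OSiEt3 chain), via alkylzinc iodide 13 (not isolated)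
Conditions: 12, Zn dust (activated by BrCH2CH2Br, Me3SiCl), LiCl, THF, 40 °C; then 9, PdCl2(DPEphos) (3 mol %), THF, 0 °C → rt
Reagents that add atoms: none
Why: Trans-selective Negishi monoalkylation of a 1,1-dibromoalkene: oxidative addition should take place at the less hindered C–Br bond trans to the alkyl chain and the coupling proceeds with retention, leaving the second bromine cis to that chain.

Step 9
Reactants: 14 (Z)-4-bromo-7-methyl-1,7-bis(triethylsilyloxy)oct-3-ene; 5 3-(benzyloxy)cyclobut-3-ene-1,2-dione
Product: 17 3-(benzyloxy)-4-methoxy-4-[(Z)-7-methyl-1,7-bis(triethylsilyloxy)oct-3-en-4-yl]cyclobut-2-en-1-one (racemic), via alkenyllithium 15 (not isolated), via lithium alkoxide 16 (not isolated)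
Conditions: 14, t-BuLi (2.0 equiv), Et2O, −78 °C; cannulate into 5, THF, −78 °C; then MeOTf, −78 → −20 °C
Reagents that add atoms: methyl trifluoromethanesulfonate, COS(=O)(=O)C(F)(F)F
Why: Bromine–lithium exchange with retention, 1,2-addition to the ketone-like carbonyl next to the benzyloxy-bearing carbon (the other carbonyl is deactivated as a vinylogous ester) and O-methylation of the alkoxide in the same flask; the quaternary centre C4 forms as a racemate and needs no control because step 10 erases it.

Step 10
Reactants: 17 3-(benzyloxy)-4-methoxy-4-[(Z)-7-methyl-1,7-bis(triethylsilyloxy)oct-3-en-4-yl]cyclobut-2-en-1-one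
Product: 20 5-(benzyloxy)-4-methoxy-3-[3-methyl-3-(triethylsilyloxy)butyl]-2-[2-(triethylsilyloxy)ethyl]phenol, via dienylketene 18 (not isolated), via cyclohexadienone 19 (not isolated)
Conditions: toluene (0.01 M, degassed), 110 °C
Reagents that add atoms: none
Why: Heating should trigger conrotatory 4π electrocyclic opening of the C1–C4 bond to dienylketene 18, whose ketene carbon and alkene CH terminus then undergo a thermally allowed disrotatory 6π electrocyclisation that forms the C1'–C2' bond and gives cyclohexa-2,4-dienone 19, which tautomerises to phenol 20. The closest known reaction is the Moore rearrangement of 4-alkenyl-4-alkoxycyclobutenones to hydroquinone monoethers. Ring B is closed in the 6π electrocyclic mode as a six-membered carbocycle, and no stereocentre remains, since C4 of 17 and C6 of 19 both become aromatic carbons. Closure requires the ring opening to send the alkenyl substituent inward, cis to the ketene, and the methoxy donor on the same carbon enforces this through its strong preference for outward rotation, while any outward-turned alkenyl isomer could only revert to 17. The substitution pattern needs no selectivity because connectivity fixes every position: ketene carbon to C2' (OH), ring CH to C3', benzyloxy carbon to C4', methoxy carbinol to C5', alkene carbons to C6' and C1'. The CH2 that the Z alkene places on the inner face should be tolerated because the attacking ketene terminus is a linear, unhindered sp carbon, as in the easy thermal reclosure of dienylketenes to 6,6-disubstituted cyclohexadienones.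

Step 11
Reactants: 20 5-(benzyloxy)-4-methoxy-3-[3-methyl-3-(triethylsilyloxy)butyl]-2-[2-(triethylsilyloxy)ethyl]phenol
Product: 21 {2-[2,4-bis(benzyloxy)-5-methoxy-6-(3-methyl-3-(triethylsilyloxy)butyl)phenyl]ethoxy}triethylsilane
Conditions: BnBr, K2CO3, DMF, rt
Reagents that add atoms: benzyl bromide, BrCc1ccccc1
Why: Williamson etherification of the phenol masks the 2'-oxygen, which would otherwise cyclise onto the later ketone or enaminone, and lets both ring B phenols be freed by one hydrogenolysis.

Step 12
Reactants: 21 {2-[2,4-bis(benzyloxy)-5-methoxy-6-(3-methyl-3-(triethylsilyloxy)butyl)phenyl]ethoxy}triethylsilane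
Product: 22 2-{2,4-bis(benzyloxy)-5-methoxy-6-[3-methyl-3-(triethylsilyloxy)butyl]phenyl}acetaldehyde
Conditions: (COCl)2, DMSO, CH2Cl2, −78 → −40 °C; then Et3N, −78 °C → rt
Reagents that add atoms: none
Why: Swern oxidation applied directly to a primary triethylsilyl ether, which the chlorosulfonium reagent desilylates and oxidises in one operation while the hindered tertiary silyl ether should stay.

Step 13
Reactants: 23 4-bromobenzene-1,3-diol
Product: 24 1-bromo-2,4-bis(methoxymethoxy)benzene
Conditions: MeOCH2Cl (2.5 equiv), i-Pr2NEt (3 equiv), CH2Cl2, 0 °C → rt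
Reagents that add atoms: chloromethyl methyl ether, COCCl; chloromethyl methyl ether (second equivalent), COCCl
Why: O-Alkylation of both phenols (Williamson-type acetal formation, one equivalent of the chloride per hydroxyl) gives protecting groups that tolerate aryllithium chemistry and fall under mild acid.

Step 14
Reactants: 24 1-bromo-2,4-bis(methoxymethoxy)benzene; 22 2-{2,4-bis(benzyloxy)-5-methoxy-6-[3-methyl-3-(triethylsilyloxy)butyl]phenyl}acetaldehyde
Product: 27 2-{2,4-bis(benzyloxy)-5-methoxy-6-[3-methyl-3-(triethylsilyloxy)butyl]phenyl}-1-[2,4-bis(methoxymethoxy)phenyl]ethan-1-ol (racemic), via aryllithium 25 (not isolated), via arylcerium dichloride 26 (not isolated)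
Conditions: 24, n-BuLi, THF, −78 °C; CeCl3 (anhydrous), −78 °C; then 22, −78 °C; aq. NH4Cl
Reagents that add atoms: none
Why: Bromine–lithium exchange and transmetalation to the weakly basic organocerium reagent should allow 1,2-addition to the enolisable arylacetaldehyde; the carbinol centre forms as a racemate and is removed in step 15.

Step 15
Reactants: 27 2-{2,4-bis(benzyloxy)-5-methoxy-6-[3-methyl-3-(triethylsilyloxy)butyl]phenyl}-1-[2,4-bis(methoxymethoxy)phenyl]ethan-1-ol
Product: 28 2-{2,4-bis(benzyloxy)-5-methoxy-6-[3-methyl-3-(triethylsilyloxy)butyl]phenyl}-1-[2,4-bis(methoxymethoxy)phenyl]ethan-1-one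
Conditions: Dess–Martin periodinane, pyridine, CH2Cl2, 0 °C → rt
Reagents that add atoms: none
Why: Dess–Martin oxidation of the secondary benzylic alcohol should give the deoxybenzoin under neutral conditions that spare the silyl, acetal and benzyl ethers.

Step 16
Reactants: 28 2-{2,4-bis(benzyloxy)-5-methoxy-6-[3-methyl-3-(triethylsilyloxy)butyl]phenyl}-1-[2,4-bis(methoxymethoxy)phenyl]ethan-1-one
Product: 30 3-[2,4-bis(benzyloxy)-6-(3-hydroxy-3-methylbutyl)-5-methoxyphenyl]-7-hydroxy-4H-chromen-4-one, via enaminone 29 (not isolated)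
Conditions: Me2NCH(OMe)2, toluene, 100 °C; evaporate; then HCl (1 M), MeOH–THF–H2O, 40 °C
Reagents that add atoms: N,N-dimethylformamide dimethyl acetal, COC(OC)N(C)C
Why: Aminomethylenation of the active methylene gives the enaminone, and acid should then remove both methoxymethyl groups and the tertiary silyl ether so that the freed 2-hydroxyl adds to the enaminone carbon and expels dimethylamine (the addition–elimination ring closure of the deoxybenzoin route to isoflavones).

Step 17
Reactants: 30 3-[2,4-bis(benzyloxy)-6-(3-hydroxy-3-methylbutyl)-5-methoxyphenyl]-7-hydroxy-4H-chromen-4-one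
Product: 31 kwakhurin hydrate, 3-[2,4-dihydroxy-6-(3-hydroxy-3-methylbutyl)-5-methoxyphenyl]-7-hydroxy-4H-chromen-4-one (no stereocentre)
Conditions: H2 (1 atm), Pd/C (10%), EtOAc–MeOH, rt
Reagents that add atoms: none
Why: Hydrogenolysis of the two benzyl aryl ethers should be faster than saturation of the aryl-shielded chromone C2–C3 bond if the reaction is stopped after uptake of two equivalents of hydrogen.

Compound list

1 | squaric acid (3,4-dihydroxycyclobut-3-ene-1,2-dione) | O=C1C(O)=C(O)C1=O | starting material
2 | benzyl alcohol | OCc1ccccc1 | starting material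
3 | dibenzyl squarate (3,4-bis(benzyloxy)cyclobut-3-ene-1,2-dione) | O=C1C(=O)C(OCc2ccccc2)=C1OCc1ccccc1 | intermediate
4 | 4-hydroxy-2,3-bis(benzyloxy)cyclobut-2-en-1-one (racemic, formed in the flask) | O=C1C(OCc2ccccc2)=C(OCc2ccccc2)C1O | intermediate
5 | 3-(benzyloxy)cyclobut-3-ene-1,2-dione | O=C1C=C(OCc2ccccc2)C1=O | intermediate
6 | propane-1,3-diol | OCCCO | starting material
7 | 3-(triethylsilyloxy)propan-1-ol | OCCCO[Si](CC)(CC)CC | intermediate
8 | 3-(triethylsilyloxy)propanal | O=CCCO[Si](CC)(CC)CC | intermediate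
9 | (4,4-dibromobut-3-enyloxy)triethylsilane | BrC(Br)=CCCO[Si](CC)(CC)CC | intermediate
10 | 3-methylbutane-1,3-diol | CC(C)(O)CCO | starting material
11 | 4-iodo-2-methylbutan-2-ol | CC(C)(O)CCI | intermediate
12 | triethyl[(4-iodo-2-methylbutan-2-yl)oxy]silane | CC(C)(CCI)O[Si](CC)(CC)CC | intermediate
13 | [3-methyl-3-(triethylsilyloxy)butyl]zinc iodide (formed in the flask) | CC(C)(CC[Zn]I)O[Si](CC)(CC)CC | intermediate
14 | (Z)-4-bromo-7-methyl-1,7-bis(triethylsilyloxy)oct-3-ene | Br/C(CCC(C)(C)O[Si](CC)(CC)CC)=C\CCO[Si](CC)(CC)CC | intermediate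
15 | alkenyllithium from 14, geometry retained, lithium cis to the CH2CH2OSiEt3 chain (formed in the flask) | [Li]/C(CCC(C)(C)O[Si](CC)(CC)CC)=C\CCO[Si](CC)(CC)CC | intermediate
16 | lithium alkoxide of 3-(benzyloxy)-4-hydroxy-4-[(Z)-7-methyl-1,7-bis(triethylsilyloxy)oct-3-en-4-yl]cyclobut-2-en-1-one (racemic, formed in the flask) | O=C1C=C(OCc2ccccc2)C1(O[Li])/C(CCC(C)(C)O[Si](CC)(CC)CC)=C\CCO[Si](CC)(CC)CC | intermediate
17 | 3-(benzyloxy)-4-methoxy-4-[(Z)-7-methyl-1,7-bis(triethylsilyloxy)oct-3-en-4-yl]cyclobut-2-en-1-one (racemic) | O=C1C=C(OCc2ccccc2)C1(OC)/C(CCC(C)(C)O[Si](CC)(CC)CC)=C\CCO[Si](CC)(CC)CC | intermediate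
18 | (3Z,5Z)-3-(benzyloxy)-4-methoxy-5-[3-methyl-3-(triethylsilyloxy)butyl]-8-(triethylsilyloxy)octa-1,3,5-trien-1-one (dienylketene, formed in the flask) | O=C=C/C(OCc1ccccc1)=C(OC)\C(CCC(C)(C)O[Si](CC)(CC)CC)=C/CCO[Si](CC)(CC)CC | intermediate
19 | 3-(benzyloxy)-4-methoxy-5-[3-methyl-3-(triethylsilyloxy)butyl]-6-[2-(triethylsilyloxy)ethyl]cyclohexa-2,4-dien-1-one (racemic, formed in the flask) | O=C1C=C(OCc2ccccc2)C(OC)=C(CCC(C)(C)O[Si](CC)(CC)CC)C1CCO[Si](CC)(CC)CC | intermediate
20 | 5-(benzyloxy)-4-methoxy-3-[3-methyl-3-(triethylsilyloxy)butyl]-2-[2-(triethylsilyloxy)ethyl]phenol | COc1c(OCc2ccccc2)cc(O)c(CCO[Si](CC)(CC)CC)c1CCC(C)(C)O[Si](CC)(CC)CC | intermediate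
21 | {2-[2,4-bis(benzyloxy)-5-methoxy-6-(3-methyl-3-(triethylsilyloxy)butyl)phenyl]ethoxy}triethylsilane | COc1c(OCc2ccccc2)cc(OCc2ccccc2)c(CCO[Si](CC)(CC)CC)c1CCC(C)(C)O[Si](CC)(CC)CC | intermediate
22 | 2-{2,4-bis(benzyloxy)-5-methoxy-6-[3-methyl-3-(triethylsilyloxy)butyl]phenyl}acetaldehyde | COc1c(OCc2ccccc2)cc(OCc2ccccc2)c(CC=O)c1CCC(C)(C)O[Si](CC)(CC)CC | intermediate
23 | 4-bromobenzene-1,3-diol | Oc1ccc(Br)c(O)c1 | starting material
24 | 1-bromo-2,4-bis(methoxymethoxy)benzene | COCOc1ccc(Br)c(OCOC)c1 | intermediate
25 | [2,4-bis(methoxymethoxy)phenyl]lithium (formed in the flask) | [Li]c1ccc(OCOC)cc1OCOC | intermediate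
26 | [2,4-bis(methoxymethoxy)phenyl]cerium dichloride (formed in the flask) | COCOc1ccc([Ce](Cl)Cl)c(OCOC)c1 | intermediate
27 | 2-{2,4-bis(benzyloxy)-5-methoxy-6-[3-methyl-3-(triethylsilyloxy)butyl]phenyl}-1-[2,4-bis(methoxymethoxy)phenyl]ethan-1-ol (racemic) | COCOc1ccc(C(O)Cc2c(OCc3ccccc3)cc(OCc3ccccc3)c(OC)c2CCC(C)(C)O[Si](CC)(CC)CC)c(OCOC)c1 | intermediate
28 | 2-{2,4-bis(benzyloxy)-5-methoxy-6-[3-methyl-3-(triethylsilyloxy)butyl]phenyl}-1-[2,4-bis(methoxymethoxy)phenyl]ethan-1-one | COCOc1ccc(C(=O)Cc2c(OCc3ccccc3)cc(OCc3ccccc3)c(OC)c2CCC(C)(C)O[Si](CC)(CC)CC)c(OCOC)c1 | intermediate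
29 | 2-{2,4-bis(benzyloxy)-5-methoxy-6-[3-methyl-3-(triethylsilyloxy)butyl]phenyl}-3-(dimethylamino)-1-[2,4-bis(methoxymethoxy)phenyl]prop-2-en-1-one (alkene geometry immaterial, formed in the flask) | COCOc1ccc(C(=O)C(=CN(C)C)c2c(OCc3ccccc3)cc(OCc3ccccc3)c(OC)c2CCC(C)(C)O[Si](CC)(CC)CC)c(OCOC)c1 | intermediate
30 | 3-[2,4-bis(benzyloxy)-6-(3-hydroxy-3-methylbutyl)-5-methoxyphenyl]-7-hydroxy-4H-chromen-4-one | COc1c(OCc2ccccc2)cc(OCc2ccccc2)c(-c2coc3cc(O)ccc3c2=O)c1CCC(C)(C)O | intermediate
31 | kwakhurin hydrate, 3-[2,4-dihydroxy-6-(3-hydroxy-3-methylbutyl)-5-methoxyphenyl]-7-hydroxy-4H-chromen-4-one | COc1c(O)cc(O)c(-c2coc3cc(O)ccc3c2=O)c1CCC(C)(C)O | target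

Total step count: 17.
Longest linear sequence: 12 steps (steps 3, 4, 5, 8, 9, 10, 11, 12, 14, 15, 16 and 17, from propane-1,3-diol).

Steps most likely to fail

Step 9. The alkenyllithium may attack the benzyloxy-bearing carbon (addition–elimination) instead of the carbonyl, or O-alkylation of the hindered tertiary alkoxide may lag behind its fragmentation on warming. The fallback sets out from 14 and 5 and separates the two events. The alkoxide 16 is protonated at −78 °C with aq. NH4Cl and the tertiary alcohol 3-(benzyloxy)-4-hydroxy-4-[(Z)-7-methyl-1,7-bis(triethylsilyloxy)oct-3-en-4-yl]cyclobut-2-en-1-one F1 is isolated. It is then etherified without passing through the free alkoxide by a Purdie-type methylation (MeI, Ag2O, K2CO3, MeCN, rt), which returns to the route at 17.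

Step 14. The arylmetal may act as a base and enolise the arylacetaldehyde, which would return starting aldehyde and aldol products. The fallback sets out from 22 and replaces carbonyl addition by acyl substitution. Pinnick oxidation (NaClO2, NaH2PO4, 2-methyl-2-butene, t-BuOH–H2O) should give 2-{2,4-bis(benzyloxy)-5-methoxy-6-[3-methyl-3-(triethylsilyloxy)butyl]phenyl}acetic acid F2. Amide coupling (MeNHOMe·HCl, EDC·HCl, HOBt, i-Pr2NEt, CH2Cl2) then gives the N-methoxy-N-methylamide of that acid F3. Addition of aryllithium 25 (THF, −78 °C) stops at the ketone through the chelated tetrahedral intermediate and returns to the route at 28, so that step 15 is no longer needed.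

Step 16. The neutral condensation at the methylene, flanked by a doubly ortho-substituted aryl group and an ortho-substituted aroyl group, may stall, so that the acid stage only returns deprotected ketone. The fallback sets out from 28 and introduces the one-carbon unit by enolate chemistry. Claisen formylation (NaH, HCO2Et, THF, 0 °C → rt) should give the hydroxymethylene ketone 2-{2,4-bis(benzyloxy)-5-methoxy-6-[3-methyl-3-(triethylsilyloxy)butyl]phenyl}-3-hydroxy-1-[2,4-bis(methoxymethoxy)phenyl]prop-2-en-1-one F4. The same acid treatment (HCl, MeOH–THF–H2O, 40 °C) then frees the ring A hydroxyls and the tertiary alcohol and closes the pyranone by hemiacetal formation and dehydration, returning to the route at 30.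

Further compounds

F1 | step 9 | 3-(benzyloxy)-4-hydroxy-4-[(Z)-7-methyl-1,7-bis(triethylsilyloxy)oct-3-en-4-yl]cyclobut-2-en-1-one (racemic) | O=C1C=C(OCc2ccccc2)C1(O)/C(CCC(C)(C)O[Si](CC)(CC)CC)=C\CCO[Si](CC)(CC)CC
F2 | step 14 | 2-{2,4-bis(benzyloxy)-5-methoxy-6-[3-methyl-3-(triethylsilyloxy)butyl]phenyl}acetic acid | COc1c(OCc2ccccc2)cc(OCc2ccccc2)c(CC(O)=O)c1CCC(C)(C)O[Si](CC)(CC)CC
F3 | step 14 | 2-{2,4-bis(benzyloxy)-5-methoxy-6-[3-methyl-3-(triethylsilyloxy)butyl]phenyl}-N-methoxy-N-methylacetamide | COc1c(OCc2ccccc2)cc(OCc2ccccc2)c(CC(=O)N(C)OC)c1CCC(C)(C)O[Si](CC)(CC)CC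
F4 | step 16 | 2-{2,4-bis(benzyloxy)-5-methoxy-6-[3-methyl-3-(triethylsilyloxy)butyl]phenyl}-3-hydroxy-1-[2,4-bis(methoxymethoxy)phenyl]prop-2-en-1-one | COCOc1ccc(C(=O)C(=CO)c2c(OCc3ccccc3)cc(OCc3ccccc3)c(OC)c2CCC(C)(C)O[Si](CC)(CC)CC)c(OCOC)c1
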